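The meeting decided to take the gas transfer as done, and to reckon from there what competes for the starting material.

    2 starting material → homo dimer (k1 = 4.4 M⁻¹ s⁻¹)
    gas phase ⇌ dissolved gas, rate k2*(csat - [dissolved gas]) (k2 = 0.83 s⁻¹, csat = 4.6 mM)
    starting material + dissolved gas ⇌ target (K3 = 1000 M⁻¹, k3 = 1.6 M⁻¹ s⁻¹)
    dissolved gas + target → over-reacted product (k4 = 0.61 M⁻¹ s⁻¹)
    dissolved gas + protic impurity → quenched reagent (k5 = 9.1 M⁻¹ s⁻¹)

starting material 27 mM; gas phase 4.6 mM (held); protic impurity 1.35 mM; time 5.0 min

- percentages count the starting material that a species holds: one homo dimer counts as two
- two of one species on the left: rate k times its square, two consumed each time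
- at the start none of the gas is dissolved
- run time (flask): 5.0 min

- target at 5.0 min, in percent of the starting material charged
- concentration of dissolved gas in solution at 2.5 min, in percent of saturation
- the change that raises the amount of target at 5.0 min, in percent of the starting material charged most ("none" if none brings more than 2 percentage points) (south-east / north-west / none)
- amount of target at 5.0 min, in percent of the starting material charged, after south-east

- south-east: doubling the saturation concentration of gas phase, all else as stated
- north-west: doubling the transfer coefficient of step 2, all else as stated

**Minutes.** The chair defended the decision. Transfer runs at 0.83 s⁻¹. Capture and impurity together drain the dissolved gas at 0.0555 s⁻¹ at the start, which is slower. So the chair held the dissolved gas near its saturation of 4.6 mM.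

The kineticist drew the consequence. Capture then becomes pseudo-first-order, with constant 0.007360 s⁻¹. Dimerisation begins at 0.238 s⁻¹, which is faster, but it slows as the starting material falls. She called their starting ratio r, here 0.0310. Integrating both losses gives the capture share: r times the natural logarithm of one plus its inverse. This estimates the part of the starting material that enters target by the forward step, with the gas at saturation, here 10.9%.

As secretary, I added my own reckoning. Over-reaction removes target at 0.002806 s⁻¹. Applied to the whole share over the whole 5.0 min, that gives my estimate of 4.68%. I set aside the way back from target, at 0.001600 s⁻¹, so this is a rough figure. On the same reckoning, south-east raises the share to 17.6% but doubles that loss, giving 3.27%, which is less. North-west leaves this reckoned share unchanged, since no transfer coefficient stands in it. So I entered "none".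

The forecast, tabled next, gave 4.5%, 99.8%, none and 3.9%, holding that “doubling saturation captures more early but burns more target”. It chose as I did, but its figures differ from mine: 4.5% against my 4.68%, and 3.9% against my 3.27%.

**Result.** The flask gave 3.91%, 99.8%, none and 3.42%; south-east moved target by −0.49 percentage points, north-west by 0.12 points. The neighbour flask with 6.8 mM of starting material has a reckoned share of 27.2%; at 5.00 min it held 10.8% target, 10.5% over-reacted product and 3.01% starting material. The flask itself has not come to rest. Its homo dimer barely moves, from 90.9% to 91.4% at 50.0 min, and its starting material reads 0% by then. Over the same span, its over-reacted product climbs from 4.21% to 8.62%, which is less than the reckoned share of 10.9%, while its target falls from 3.91% to 0.00857%.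

The constants come from no measurement; the result is computed.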